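**Assumption:** the target has no stereocentres, only two E-trisubstituted alkenes and a tetrasubstituted ring alkene. E-geometry is therefore the only stereochemical element, and no enantiocontrol is needed.

## Retrosynthetic overview
1. Disconnect the aryl–CH2 bond by a Pd-catalysed allyl–aryl Suzuki coupling. This gives a 2,5-bis(MOM-oxy)phenyl-Bpin, made by Ir-catalysed C–H borylation of bis-MOM hydroquinone, and a C20 cyclogeranylgeranyl-type allylic carbonate.
2. Disconnect the carbonate by two Negishi couplings: the alkenyl C6–C5 bond, and the hindered ring C1'–C9 bond to a 2,6,6-trimethylcyclohexenyl triflate.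
3. Both E-trisubstituted alkenes come from one Zr-catalysed carboalumination building block (Br–CH2CH2–C(Me)=CH–I). It is used twice, once directly and once after conversion to the ester.
4. No ring is constructed: the cyclohexane comes from 2-methylcyclohexanone (two methylations, then enol triflation) and the arene from hydroquinone.

## Route

**Step 1**
Reactants: 1 2-methylcyclohexanone
Product: 2 2,6-dimethylcyclohexanone (cis/trans mixture)
Conditions: LDA, THF, −78 °C; then MeI, −78 °C → rt
Reagents that add atoms: MeI (CI)
Why: Kinetic enolisation occurs at the less substituted C6, and SN2 methylation follows. The new C6 stereocentre is a cis/trans mixture that is erased by enolisation in the next step.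

**Step 2**
Reactants: 2 2,6-dimethylcyclohexanone
Product: 3 2,2,6-trimethylcyclohexanone
Conditions: KHMDS (1.05 equiv), THF, −78 → 0 °C; then MeI, −78 °C → rt
Reagents that add atoms: MeI (CI)
Why: Enolisation at either equivalent tertiary α-C–H followed by C-methylation installs the gem-dimethyl quaternary carbon. One equivalent of base limits over-methylation, because the product has only one α-H.

**Step 3**
Reactants: 3 2,2,6-trimethylcyclohexanone
Product: 4 2,6,6-trimethylcyclohex-1-en-1-yl triflate
Conditions: KHMDS, THF, −78 °C; then PhNTf2, −78 °C → rt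
Reagents that add atoms: PhNTf2 (O=S(=O)(N(c1ccccc1)S(=O)(=O)C(F)(F)F)C(F)(F)F)
Why: Only C6 carries an enolisable H, so enol triflation (N-triflimide O-sulfonylation) necessarily gives the tetrasubstituted alkenyl triflate. The C6 stereocentre is destroyed.

**Step 4**
Reactants: 5 4-bromo-1-butyne
Product: 6 (E)-4-bromo-1-iodo-2-methylbut-1-ene
Conditions: Me3Al, Cp2ZrCl2 (cat.), ClCH2CH2Cl, 0 °C → rt; then I2, THF, −30 °C
Reagents that add atoms: Me3Al (C[Al](C)C); I2 (II)
Why: Negishi Zr-catalysed carboalumination adds Me and Al syn across the terminal alkyne, so iodination gives the E-trisubstituted alkenyl iodide with the alkyl bromide untouched.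

**Step 5**
Reactants: 6 (E)-4-bromo-1-iodo-2-methylbut-1-ene (half of the material from Step 4)
Product: 7 ethyl (E)-5-bromo-3-methylpent-2-enoate
Conditions: CO (1 atm), EtOH, Pd(PPh3)4 (3 mol %), i-Pr2NEt, MeCN, 50 °C
Reagents that add atoms: CO ([C-]#[O+]); EtOH (CCO)
Why: Pd-catalysed alkoxycarbonylation of an alkenyl iodide proceeds with retention of configuration, and the unactivated primary alkyl bromide does not insert Pd(0).

**Step 6**
Reactants: 7 ethyl (E)-5-bromo-3-methylpent-2-enoate; 6 (E)-4-bromo-1-iodo-2-methylbut-1-ene
Product: 8 ethyl (2E,6E)-9-bromo-3,7-dimethylnona-2,6-dienoate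
Conditions: 7: Zn dust (TMSCl/BrCH2CH2Br-activated), LiCl, DMA, 50 °C. The organozinc solution is decanted from excess Zn and 6 is added with Pd(PPh3)4 (5 mol %), THF, rt.
Reagents that add atoms: none
Why: Negishi sp2–sp3 coupling occurs chemoselectively at the alkenyl iodide, and the E-geometry of both alkenes is retained.

**Step 7**
Reactants: 8 ethyl (2E,6E)-9-bromo-3,7-dimethylnona-2,6-dienoate; 4 2,6,6-trimethylcyclohex-1-en-1-yl triflate
Product: 9 ethyl (2E,6E)-3,7-dimethyl-9-(2,6,6-trimethylcyclohex-1-en-1-yl)nona-2,6-dienoate
Conditions: 8: Zn dust, LiCl, DMA, 50 °C; then 4, Pd-PEPPSI-IPent (5 mol %), LiBr, THF/NMP, 50 °C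
Reagents that add atoms: none
Why: Proposed new method: a Negishi coupling of a doubly α-branched, tetrasubstituted cycloalkenyl triflate with a functionalised primary alkylzinc (bearing an E-enoate), which is a substrate class not shown to couple. Oxidative addition of the hindered enol triflate to a Pd(0) complex of the flexible, bulky IPent NHC gives an alkenyl–Pd(II) species with no β-H on the ring side. LiBr converts it to the alkenyl–Pd–Br and aids transmetalation, and the bulky NHC drives reductive elimination. The closest known reactions are Pd-PEPPSI-IPent Negishi couplings of hindered aryl halides and Fe- or Pd-catalysed couplings of enol triflates. No stereocentre is formed and the alkene geometries are retained.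

**Step 8**
Reactants: 9 ethyl ester of the C20 cyclic dienoate
Product: 10 (2E,6E)-3,7-dimethyl-9-(2,6,6-trimethylcyclohex-1-en-1-yl)nona-2,6-dien-1-ol
Conditions: DIBAL-H (2.5 equiv), CH2Cl2, −78 °C
Reagents that add atoms: none (DIBAL-H delivers H only)
Why: 1,2-Reduction of the unsaturated ester to the allylic alcohol leaves all three alkenes intact, and the geometry is unchanged.

**Step 9**
Reactants: 11-precursor alcohol 10
Product: 11 methyl (2E,6E)-3,7-dimethyl-9-(2,6,6-trimethylcyclohex-1-en-1-yl)nona-2,6-dienyl carbonate
Conditions: ClCO2Me, pyridine, DMAP (cat.), CH2Cl2, 0 °C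
Reagents that add atoms: methyl chloroformate (COC(=O)Cl)
Why: O-Acylation gives a π-allyl-Pd precursor that is stable on silica.

**Step 10**
Reactants: 12 hydroquinone
Product: 13 1,4-bis(methoxymethoxy)benzene
Conditions: MOMCl, i-Pr2NEt, CH2Cl2, 0 °C → rt
Reagents that add atoms: MOMCl (COCCl)
Why: MOM acetals protect both phenols. They survive the Ir and Pd steps and can be removed later without acid strong enough to damage the polyene.

**Step 11**
Reactants: 13 1,4-bis(methoxymethoxy)benzene (arene in excess)
Product: 14 2-[2,5-bis(methoxymethoxy)phenyl]-4,4,5,5-tetramethyl-1,3,2-dioxaborolane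
Conditions: B2pin2, [Ir(OMe)(cod)]2 (1.5 mol %), dtbpy, THF, 80 °C
Reagents that add atoms: B2pin2 (CC1(C)OB(OB2OC(C)(C)C(C)(C)O2)OC1(C)C)
Why: Ir-catalysed C–H borylation. All four arene C–H bonds are equivalent, so it gives a single regioisomer, and excess arene suppresses diborylation.

**Step 12**
Reactants: 14 arylboronate; 11 allylic carbonate
Product: 15 bis-MOM ether of jaspaquinol
Conditions: Pd(PPh3)4 (5 mol %), K3PO4, dioxane, 80 °C
Reagents that add atoms: none
Why: Pd(0) ionises the carbonate to a π-allyl-Pd species. After transmetalation from the boronate, reductive elimination occurs at the unhindered primary terminus, which forms the aryl–CH2 bond and retains the E-alkene (Tsuji–Trost-type Suzuki–Miyaura allyl–aryl coupling).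

**Step 13**
Reactants: 15 bis-MOM ether
Product: 16 jaspaquinol
Conditions: ZnBr2, n-PrSH, CH2Cl2, 0 °C → rt, under Ar
Reagents that add atoms: none
Why: Mild Lewis-acid/thiol cleavage of the MOM acetals gives the free hydroquinone without isomerising or cyclising the alkenes.

## Compound list
1 | 2-methylcyclohexanone | CC1CCCCC1=O | starting material
2 | 2,6-dimethylcyclohexanone | CC1CCCC(C)C1=O | intermediate
3 | 2,2,6-trimethylcyclohexanone | CC1CCCC(C)(C)C1=O | intermediate
4 | 2,6,6-trimethylcyclohex-1-en-1-yl triflate | CC1=C(OS(=O)(=O)C(F)(F)F)C(C)(C)CCC1 | intermediate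
5 | 4-bromo-1-butyne | C#CCCBr | starting material
6 | (E)-4-bromo-1-iodo-2-methylbut-1-ene | BrCC/C(C)=C/I | intermediate
7 | ethyl (E)-5-bromo-3-methylpent-2-enoate | CCOC(=O)/C=C(C)/CCBr | intermediate
8 | ethyl (2E,6E)-9-bromo-3,7-dimethylnona-2,6-dienoate | CCOC(=O)/C=C(C)/CC/C=C(C)/CCBr | intermediate
9 | ethyl (2E,6E)-3,7-dimethyl-9-(2,6,6-trimethylcyclohex-1-en-1-yl)nona-2,6-dienoate | CCOC(=O)/C=C(C)/CC/C=C(C)/CCC1=C(C)CCCC1(C)C | intermediate
10 | (2E,6E)-3,7-dimethyl-9-(2,6,6-trimethylcyclohex-1-en-1-yl)nona-2,6-dien-1-ol | OC/C=C(C)/CC/C=C(C)/CCC1=C(C)CCCC1(C)C | intermediate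
11 | methyl carbonate of 10 | COC(=O)OC/C=C(C)/CC/C=C(C)/CCC1=C(C)CCCC1(C)C | intermediate
12 | hydroquinone | Oc1ccc(O)cc1 | starting material
13 | 1,4-bis(methoxymethoxy)benzene | COCOc1ccc(OCOC)cc1 | intermediate
14 | 2-[2,5-bis(methoxymethoxy)phenyl]-4,4,5,5-tetramethyl-1,3,2-dioxaborolane | COCOc1ccc(OCOC)c(c1)B1OC(C)(C)C(C)(C)O1 | intermediate
15 | bis-MOM ether of jaspaquinol | COCOc1ccc(OCOC)c(C/C=C(C)/CC/C=C(C)/CCC2=C(C)CCCC2(C)C)c1 | intermediate
16 | jaspaquinol | CC1=C(CC/C(C)=C/CC/C(C)=C/Cc2cc(O)ccc2O)C(C)(C)CCC1 | target

## Summary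
Total steps: 13. Longest linear sequence: 8 (5→6→7→8→9→10→11→15→16, or equivalently 1→2→3→4→9→10→11→15→16).

Three steps most likely to fail:
1. **Step 7 (proposed new Negishi coupling).** Hindrance at the tetrasubstituted triflate may give protodezincation or reduction of the triflate. Fallback (known chemistry): make the tosylhydrazone of 3 and do a Shapiro formylation to β-cyclocitral. Aldol with acetone gives β-ionone, and selective hydrogenation of the side-chain enone gives dihydro-β-ionone. Then run a Julia–Kocienski olefination with the sulfone derived from 7, which gives ester 9 after E/Z separation.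
2. **Step 12 (allyl–aryl Suzuki coupling).** It may give branched regioisomers or E/Z scrambling through the π-allyl-Pd intermediate. Fallback: convert 10 to the allylic bromide (PBr3), then use directed ortho-lithiation of 13 (n-BuLi, TMEDA) and CuI-catalysed SN2 allylation, followed by Step 13.
3. **Step 11 (Ir-catalysed C–H borylation).** Hindrance ortho to OMOM may cause low conversion or diborylation. Fallback: NBS bromination of 13, then Miyaura borylation (B2pin2, Pd(dppf)Cl2, KOAc) to give 14.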